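## Retrosynthetic overview

1. The C8 CH2OH comes from an ester. The 14-membered ring is the only ring made, and it is closed late at C12–C13 by an sp2–sp3 B-alkyl Suzuki coupling of an acyclic iodo-polyene.
2. C7=C8 (CH2OH trans to C6) comes from an E-selective Horner–Wadsworth–Emmons union of a C1–C7 ester/aldehyde with a C8–C12 iodo-phosphonate.
3. One NHC–Cu SN2′ alkenylation of an (E)-allyl phosphate sets C1, attaches the whole exo-methylene side chain (from sulcatone) and leaves the C13=C14 vinyl handle.
4. The (Z)-C3=C4 olefin (C2–C7 plus its methyl) is the ring-locked cis olefin of Birch-reduced 4-methylanisole. It is released by an allyl-selective Baeyer–Villiger cut of C2–C7, not by ozonolysis of the enol ether.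
5. Ring order: the arene ring is dearomatised and opened in steps 1–2, and the macrocycle is formed in step 13.

Assumption: cembrane locants are used (C1 = stereocentre, C2 next towards the Z-olefin, C15 = side-chain sp2 carbon), the SMILES is read as 1R, 3Z, 7E (ring-cis), 11E, and the catalyst antipode in step 8 is the one that gives (S)-12, its sense being assigned by analogy.

## Route

**Step 1**
Reactants: 1 4-methylanisole
Product: 3 4-methylcyclohex-3-en-1-one, via Birch enol ether 2 (not isolated)
Conditions: Li (2.5 equiv), NH3(l)/THF/t-BuOH, −78 → −33 °C; NH3 off; then (CO2H)2 (0.1 equiv), MeOH/H2O, 20 °C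
Reagents that add atoms: water (O)
Why: Birch reduction breaks the aromaticity to the 1,4-diene with OMe and Me on sp2 carbons, and mild enol-ether hydrolysis keeps the olefin β,γ, so the future C3=C4 bond is locked cis (C2 cis to C5) by the six-membered ring.

**Step 2**
Reactants: 3 4-methylcyclohex-3-en-1-one
Product: 5 methyl (Z)-6-hydroxy-4-methylhex-4-enoate, via allylic lactone 4 (not isolated)
Conditions: (TMSO)2 (1.3 equiv), TMSOTf (10 mol %), CH2Cl2, −40 °C; then MeOH, K2CO3 (0.2 equiv), 0 °C
Reagents that add atoms: bis(trimethylsilyl) peroxide (C[Si](C)(C)OO[Si](C)(C)C); methanol (CO)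
Why: This is a Baeyer–Villiger oxidation with a non-epoxidising peroxide in which the allylic CH2 migrates in preference to the plain CH2, so the C2–C7 bond is cut, the ring-cis olefin becomes the (Z)-trisubstituted alkene, and transesterification opens the seven-membered lactone.

**Step 3**
Reactants: 5 methyl (Z)-6-hydroxy-4-methylhex-4-enoate
Product: 6 methyl (Z)-6-bromo-4-methylhex-4-enoate
Conditions: CBr4, PPh3, CH2Cl2, 0 °C
Reagents that add atoms: carbon tetrabromide (BrC(Br)(Br)Br)
Why: The Appel reaction converts the neryl-type primary allylic alcohol into the bromide under neutral SN2 conditions, without Z/E leakage and without touching the ester.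

**Step 4**
Reactants: 6 methyl (Z)-6-bromo-4-methylhex-4-enoate
Product: 7 methyl (Z)-4-methylocta-4,7-dienoate
Conditions: CH2=CHMgBr (1.2 equiv), CuI (10 mol %), THF, −78 → −30 °C
Reagents that add atoms: vinylmagnesium bromide (C=C[Mg]Br)
Why: In this copper-catalysed allylic substitution the γ,γ-disubstituted terminus blocks SN2′, so vinyl is delivered at C2 (SN2) with the Z geometry kept, and this coupling outruns addition to the ester at low temperature.

**Step 5**
Reactants: 7 methyl (Z)-4-methylocta-4,7-dienoate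
Product: 8 methyl (4Z,7E)-9-[(diethoxyphosphoryl)oxy]-4-methylnona-4,7-dienoate
Conditions: diethyl allyl phosphate (3 equiv), Hoveyda–Grubbs II (5 mol %), CH2Cl2, 40 °C; minor 7Z isomer removed on AgNO3–SiO2
Reagents that add atoms: diethyl allyl phosphate (C=CCOP(=O)(OCC)OCC)
Why: In this olefin cross-metathesis only the monosubstituted alkene of 7 reacts (the trisubstituted Z-olefin is inert), and the allylic-oxygen partner gives the thermodynamic E-allyl phosphate directly.

**Step 6**
Reactants: 9 6-methylhept-5-en-2-one (sulcatone)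
Product: 10 6-methylhepta-1,5-dien-2-yl trifluoromethanesulfonate
Conditions: LDA (1.05 equiv), THF, −78 °C; PhNTf2, −78 → 0 °C
Reagents that add atoms: N-phenylbis(trifluoromethanesulfonimide) (O=S(=O)(N(c1ccccc1)S(=O)(=O)C(F)(F)F)C(F)(F)F)
Why: Kinetic enolate O-triflation works because LDA removes a proton from the methyl side, which gives the 1,1-disubstituted enol triflate that already carries the =CH2 and homoprenyl groups of the side chain.

**Step 7**
Reactants: 10 6-methylhepta-1,5-dien-2-yl trifluoromethanesulfonate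
Product: 11 2-(6-methylhepta-1,5-dien-2-yl)-4,4,5,5-tetramethyl-1,3,2-dioxaborolane
Conditions: B2pin2 (1.1 equiv), PdCl2(PPh3)2 (3 mol %), PPh3, PhOK (1.5 equiv), toluene, 50 °C
Reagents that add atoms: bis(pinacolato)diboron (CC1(C)OB(OC1(C)C)B1OC(C)(C)C(C)(C)O1)
Why: Miyaura borylation of the alkenyl triflate under the mild phenoxide protocol gives the alkenyl boronate and leaves the isolated trisubstituted olefin untouched.

**Step 8**
Reactants: 8 methyl (4Z,7E)-9-[(diethoxyphosphoryl)oxy]-4-methylnona-4,7-dienoate + 11 alkenyl pinacol boronate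
Product: 12 methyl (4Z,7S)-7-ethenyl-4,12-dimethyl-8-methylidenetrideca-4,11-dienoate
Conditions: 11 (1.5 equiv), CuCl (5 mol %), chiral sulfonate-bearing imidazolinium salt (5.5 mol %), NaOMe (1.5 equiv), THF, 22 °C
Reagents that add atoms: none
Why: In this NHC–Cu-catalysed enantioselective allylic substitution the alkenyl-copper formed by B→Cu exchange attacks C1 anti-SN2′, so the chiral NHC sets the C1 stereocentre by facial selection while the same step installs the complete side chain and the C13=C14 vinyl group.

**Step 9**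
Reactants: 13 pent-3-yn-1-ol
Product: 14 (E)-4-iodopent-3-en-1-ol
Conditions: Cp2Zr(H)Cl (2.5 equiv), THF, 20 → 40 °C; then I2, 0 °C
Reagents that add atoms: iodine (II)
Why: In this hydrozirconation–iodination, syn H–Zr addition and equilibration with excess Schwartz reagent put Zr on the methyl-bearing carbon, and iodinolysis with retention fixes the E geometry of the future C11=C12 bond.

**Step 10**
Reactants: 14 (E)-4-iodopent-3-en-1-ol
Product: 15 (E)-2,5-diiodopent-2-ene
Conditions: I2, PPh3, imidazole, CH2Cl2, 0 °C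
Reagents that add atoms: iodine (II)
Why: Appel-type (Garegg–Samuelsson) iodination converts only the primary alcohol, and the vinyl iodide is inert to these conditions.

**Step 11**
Reactants: 15 (E)-2,5-diiodopent-2-ene + 16 triethyl phosphonoacetate
Product: 17 ethyl (E)-2-(diethoxyphosphoryl)-6-iodohept-5-enoate (racemic at C2)
Conditions: NaH (1.0 equiv), 16 (1.3 equiv), THF/DMF, 0 → 50 °C
Reagents that add atoms: none
Why: In this phosphonoacetate alkylation the soft stabilised carbanion displaces only the sp3 iodide, and the stereocentre it creates is erased in the later olefination.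

**Step 12**
Reactants: 12 methyl (4Z,7S)-7-ethenyl-4,12-dimethyl-8-methylidenetrideca-4,11-dienoate + 17 iodo-phosphonate
Product: 19 ethyl (2E,6Z,9S)-9-ethenyl-2-[(3E)-4-iodopent-3-en-1-yl]-6,14-dimethyl-10-methylidenepentadeca-2,6,13-trienoate, via aldehyde 18 (not isolated)
Conditions: DIBAL-H (1.1 equiv), toluene, −78 °C; then 17/NaH in THF by cannula, −78 → 20 °C; minor 2Z isomer removed by chromatography
Reagents that add atoms: none
Why: In this one-pot ester half-reduction and Horner–Wadsworth–Emmons olefination, the aluminium hemiacetal releases the aldehyde on warming and the α-alkyl phosphonate anion gives the E-enoate (ester trans to C6), which is the C7=C8 geometry of the target.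

**Step 13**
Reactants: 19 acyclic iodo-pentaene ester
Product: 21 ethyl (1E,5Z,8R,11E)-5,11-dimethyl-8-(6-methylhepta-1,5-dien-2-yl)cyclotetradeca-1,5,11-triene-1-carboxylate, via alkylborane 20 (not isolated)
Conditions: Cy2BH (1.1 equiv, from BH3·THF + cyclohexene), THF, 0 → 20 °C; then slow addition to Pd(dppf)Cl2 (15 mol %), AsPh3, Cs2CO3 (3 equiv), DMF/THF/H2O, 50 °C, 1 mM
Reagents that add atoms: none
Why: In this hydroboration and B-alkyl Suzuki–Miyaura macrocyclisation the bulky dialkylborane takes the monosubstituted vinyl much faster than the 1,1-disubstituted or trisubstituted olefins, and the primary alkyl group then couples with the vinyl iodide with retention, closing C12–C13 with 11E and leaving C1 untouched.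

**Step 14**
Reactants: 21 macrocyclic ethyl ester
Product: 22 [(1E,5Z,8R,11E)-5,11-dimethyl-8-(6-methylhepta-1,5-dien-2-yl)cyclotetradeca-1,5,11-trien-1-yl]methanol (target)
Conditions: DIBAL-H (2.5 equiv), CH2Cl2, −78 → 0 °C
Reagents that add atoms: none
Why: DIBAL-H reduces the enoate 1,2 to the allylic alcohol without changing any olefin geometry or the stereocentre.

## Compound list

1 | 4-methylanisole | COc1ccc(C)cc1 | starting material
2 | 1-methoxy-4-methylcyclohexa-1,4-diene | COC1=CCC(C)=CC1 | intermediate
3 | 4-methylcyclohex-3-en-1-one | CC1=CCC(=O)CC1 | intermediate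
4 | 5-methyl-4,7-dihydrooxepin-2(3H)-one | CC1=CCOC(=O)CC1 | intermediate
5 | methyl (Z)-6-hydroxy-4-methylhex-4-enoate | OC/C=C(/C)CCC(=O)OC | intermediate
6 | methyl (Z)-6-bromo-4-methylhex-4-enoate | BrC/C=C(/C)CCC(=O)OC | intermediate
7 | methyl (Z)-4-methylocta-4,7-dienoate | C=CC/C=C(/C)CCC(=O)OC | intermediate
8 | methyl (4Z,7E)-9-[(diethoxyphosphoryl)oxy]-4-methylnona-4,7-dienoate | CCOP(=O)(OCC)OC/C=C/C/C=C(/C)CCC(=O)OC | intermediate
9 | 6-methylhept-5-en-2-one | CC(=O)CCC=C(C)C | starting material
10 | 6-methylhepta-1,5-dien-2-yl trifluoromethanesulfonate | C=C(CCC=C(C)C)OS(=O)(=O)C(F)(F)F | intermediate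
11 | 2-(6-methylhepta-1,5-dien-2-yl)-4,4,5,5-tetramethyl-1,3,2-dioxaborolane | C=C(CCC=C(C)C)B1OC(C)(C)C(C)(C)O1 | intermediate
12 | methyl (4Z,7S)-7-ethenyl-4,12-dimethyl-8-methylidenetrideca-4,11-dienoate | C=C(CCC=C(C)C)[C@H](C=C)C/C=C(/C)CCC(=O)OC | intermediate
13 | pent-3-yn-1-ol | CC#CCCO | starting material
14 | (E)-4-iodopent-3-en-1-ol | C/C(I)=C\CCO | intermediate
15 | (E)-2,5-diiodopent-2-ene | C/C(I)=C\CCI | intermediate
16 | triethyl phosphonoacetate | CCOC(=O)CP(=O)(OCC)OCC | starting material
17 | ethyl (E)-2-(diethoxyphosphoryl)-6-iodohept-5-enoate | CCOC(=O)C(CC/C=C(\C)I)P(=O)(OCC)OCC | intermediate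
18 | (4Z,7S)-7-ethenyl-4,12-dimethyl-8-methylidenetrideca-4,11-dienal | C=C(CCC=C(C)C)[C@H](C=C)C/C=C(/C)CCC=O | intermediate
19 | ethyl (2E,6Z,9S)-9-ethenyl-2-[(3E)-4-iodopent-3-en-1-yl]-6,14-dimethyl-10-methylidenepentadeca-2,6,13-trienoate | C=C(CCC=C(C)C)[C@H](C=C)C/C=C(/C)CC/C=C(/C(=O)OCC)CC/C=C(\C)I | intermediate
20 | (R)-B-alkyl dicyclohexylborane from 19 (vinyl converted into CH2CH2–B(c-C6H11)2) | C=C(CCC=C(C)C)[C@H](CCB(C1CCCCC1)C1CCCCC1)C/C=C(/C)CC/C=C(/C(=O)OCC)CC/C=C(\C)I | intermediate
21 | ethyl (1E,5Z,8R,11E)-5,11-dimethyl-8-(6-methylhepta-1,5-dien-2-yl)cyclotetradeca-1,5,11-triene-1-carboxylate | C=C(CCC=C(C)C)[C@H]1C/C=C(/C)CC/C=C(/C(=O)OCC)CC/C=C(\C)CC1 | intermediate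
22 | [(1E,5Z,8R,11E)-5,11-dimethyl-8-(6-methylhepta-1,5-dien-2-yl)cyclotetradeca-1,5,11-trien-1-yl]methanol | C=C(CCC=C(C)C)[C@H]1C/C=C(/C)CC/C=C(/CO)CC/C=C(\C)CC1 | target

## Step count

- Total steps: 14.
- Longest linear sequence: 9 (steps 1, 2, 3, 4, 5, 8, 12, 13, 14).

## Steps most likely to fail, with fallbacks

**Step 2 (chemo- and regioselective Baeyer–Villiger).** The risks are acid-induced conjugation of the β,γ-enone, epoxidation, and migration of the wrong CH2. The fallback avoids the ketone altogether. It sets out from 2, which is isomerised with KOt-Bu in DMSO to the conjugated 1-methoxy-4-methylcyclohexa-1,3-diene F1. Its enol-ether C=C alone is cleaved with one equivalent of ozone (CH2Cl2/MeOH, −78 °C) to methyl (Z)-4-methyl-6-oxohex-4-enoate F2. This labile Z-enal is reduced at once in the same flask with NaBH4/CeCl3. The fallback comes back to the route at 5.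

**Step 8 (enantioselective SN2′ alkenylation with a 1,1-disubstituted alkenyl boronate).** The risks are low ee with the alkyl-substituted phosphate and SN2 leakage. The fallback sets C1 with an auxiliary by a lavandulyl-type deconjugative alkylation, and it sets out from 6.
- (E)-Geranic acid is coupled (PivCl, Et3N, LiCl) with (R)-4-benzyloxazolidin-2-one to give (R)-4-benzyl-3-[(E)-3,7-dimethylocta-2,6-dienoyl]oxazolidin-2-one F3.
- NaHMDS at −78 °C removes a proton from the γ-methyl group cis to the carbonyl. The dienolate is alkylated at Cα by 6, anti to the benzyl group, to give the α-alkylated β,γ-unsaturated (R)-imide F4.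
- LiBH4/MeOH reduces the imide faster than the methyl ester and gives the (R)-primary alcohol F5.
- Dess–Martin oxidation gives the (R)-aldehyde F6.
- Salt-free Ph3P=CH2 at −78 °C converts F6 into the vinyl compound, so the fallback comes back at 12.

**Step 13 (B-alkyl Suzuki macrocyclisation).** The risks are oligomerisation, protodeboronation, and competing hydroboration of the exo-methylene. The fallback closes the ring at C7=C8 instead, and it sets out from 12 (with 17).
- Cy2BH converts 12 into the (R)-alkylborane ester F7.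
- F7 is coupled intermolecularly with 17 (Pd(dppf)Cl2, Cs2CO3) to give the (R)-phosphonate diester F8.
- NaHMDS (1 equiv) masks the phosphonoacetate as its enolate, and DIBAL-H at −78 °C then reduces only the methyl ester, giving the (R)-phosphonate aldehyde F9.
- F9 closes by intramolecular Horner–Wadsworth–Emmons reaction on dilution and warming, or after isolation with LiCl/DBU in MeCN at 1 mM. The fallback comes back at 21.

## Further compounds

F1 | step 2 | 1-methoxy-4-methylcyclohexa-1,3-diene | COC1=CC=C(C)CC1
F2 | step 2 | methyl (Z)-4-methyl-6-oxohex-4-enoate | O=C/C=C(/C)CCC(=O)OC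
F3 | step 8 | (R)-4-benzyl-3-[(E)-3,7-dimethylocta-2,6-dienoyl]oxazolidin-2-one | CC(C)=CCC/C(C)=C/C(=O)N1[C@H](Cc2ccccc2)COC1=O
F4 | step 8 | methyl (4Z,7R)-7-{[(R)-4-benzyl-2-oxooxazolidin-3-yl]carbonyl}-4,12-dimethyl-8-methylidenetrideca-4,11-dienoate | C=C(CCC=C(C)C)[C@H](C(=O)N1[C@H](Cc2ccccc2)COC1=O)C/C=C(/C)CCC(=O)OC
F5 | step 8 | methyl (4Z,7R)-7-(hydroxymethyl)-4,12-dimethyl-8-methylidenetrideca-4,11-dienoate | C=C(CCC=C(C)C)[C@H](CO)C/C=C(/C)CCC(=O)OC
F6 | step 8 | methyl (4Z,7R)-7-formyl-4,12-dimethyl-8-methylidenetrideca-4,11-dienoate | C=C(CCC=C(C)C)[C@H](C=O)C/C=C(/C)CCC(=O)OC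
F7 | step 13 | methyl (4Z,7R)-7-[2-(dicyclohexylboranyl)ethyl]-4,12-dimethyl-8-methylidenetrideca-4,11-dienoate | C=C(CCC=C(C)C)[C@H](CCB(C1CCCCC1)C1CCCCC1)C/C=C(/C)CCC(=O)OC
F8 | step 13 | (R)-diester from F7 and 17: C13–C12 joined (11E), methyl ester at C7, ethyl diethylphosphonoacetate unit at C8 | C=C(CCC=C(C)C)[C@H](CC/C(C)=C/CCC(C(=O)OCC)P(=O)(OCC)OCC)C/C=C(/C)CCC(=O)OC
F9 | step 13 | (R)-aldehyde from F8 (C7 methyl ester reduced to CHO, phosphonoacetate kept) | C=C(CCC=C(C)C)[C@H](CC/C(C)=C/CCC(C(=O)OCC)P(=O)(OCC)OCC)C/C=C(/C)CCC=O
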